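**Retrosynthetic overview**

1. Ring numbering: C1 (=C–CH2O-isobutyrate), C2 (=CH), C3 (CH2), C4 (CH with the side chain), C5 (CH2), C6 (CHOH). The skipped diene is cut at the side-chain C(=CH2)–CH2 bond: a ruthenium-catalysed Alder-ene coupling of a ring alkyne with a homoallylic alcohol ester made from (S)-2-methylglycidol.
2. The ring alkyne goes back to a bridged lactone, a 6-oxabicyclo[3.2.1]oct-3-en-7-one. Its carbonyl carbon is the future C(=CH2) carbon on C4 and its ring oxygen is the C6 hydroxyl oxygen (lactol, then one-carbon homologation to the alkyne).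
3. Key disconnection C2–C3: the bridged lactone arises from a γ-alkenyl α-methylene-γ-butyrolactone by 6-endo cyclisation of a vinyl radical at C2 onto the exocyclic CH2 (C3). The cyclohexene, the only ring of the target, is closed last, onto the temporary lactone ring made one step earlier.
4. Enabling feature: C4 and C6 are 1,3-cis on the cyclohexene, so the C6 oxygen and the first side-chain carbon can be joined as a five-membered lactone (O–C6–C5–C4–C=O) with C3 as its exocyclic methylene. This ring makes C3 a radical acceptor and allows only the cis-bridged product.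
5. The methylene lactone comes from a β-bromo enal (four steps from 2,2-dimethyl-1,3-dioxan-5-one) and ethyl 2-(bromomethyl)acrylate by catalytic asymmetric 2-(ethoxycarbonyl)allylation, which sets C6.

Key step: step 6

Remark on the chemistry: the bromoalkene intermediates before the key step are carried as E/Z mixtures, because the σ-vinyl radical inverts faster than it cyclises; the enantiomer of the chromium ligand in step 5 is assumed to be the one that gives the 5S lactone.

**Route**

Step 1
Reactants: 1 2,2-dimethyl-1,3-dioxan-5-one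
Product: 2 5-(bromomethylidene)-2,2-dimethyl-1,3-dioxane
Conditions: Ph3P+CH2Br Br−, KOtBu, THF, −78 °C to rt
Reagents that add atoms: (bromomethyl)triphenylphosphonium bromide, BrC[P+](c1ccccc1)(c1ccccc1)c1ccccc1.[Br-]
Why: Wittig bromomethylenation of the ketone with the non-stabilised ylide should give the vinyl bromide; the dioxane is symmetric, so no alkene isomers and no stereocentre arise.

Step 2
Reactants: 2 5-(bromomethylidene)-2,2-dimethyl-1,3-dioxane
Product: 3 2-(bromomethylidene)propane-1,3-diol
Conditions: Dowex 50W (H+ form), MeOH, rt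
Reagents that add atoms: none
Why: Acid-catalysed transacetalisation should free the 1,3-diol while the vinyl bromide stays inert.

Step 3
Reactants: 3 2-(bromomethylidene)propane-1,3-diol
Product: 4 3-bromo-2-({[tert-butyl(dimethyl)silyl]oxy}methyl)prop-2-en-1-ol
Conditions: NaH (1.0 equiv), THF, 0 °C; t-BuMe2SiCl (1.0 equiv)
Reagents that add atoms: tert-butyl(chloro)dimethylsilane, CC(C)(C)[Si](C)(C)Cl
Why: O-Silylation of the diol through its monosodium alkoxide should stop after one silyl group; the two hydroxyls differ only in lying cis or trans to bromine, so an E/Z pair forms.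

Step 4
Reactants: 4 3-bromo-2-({[tert-butyl(dimethyl)silyl]oxy}methyl)prop-2-en-1-ol
Product: 5 3-bromo-2-({[tert-butyl(dimethyl)silyl]oxy}methyl)prop-2-enal
Conditions: MnO2, CH2Cl2, rt
Reagents that add atoms: none
Why: MnO2 oxidation of a primary allylic alcohol should give the enal without touching the silyl ether or the vinyl bromide.

Step 5
Reactants: 5 3-bromo-2-({[tert-butyl(dimethyl)silyl]oxy}methyl)prop-2-enal; 6 ethyl 2-(bromomethyl)prop-2-enoate
Product: 9 (5S)-5-[1-bromo-3-{[tert-butyl(dimethyl)silyl]oxy}prop-1-en-2-yl]-3-methylideneoxolan-2-one, via silyl ether 7 (not isolated), via hydroxy ester 8 (not isolated)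
Conditions: CrCl2 (10 mol %), tridentate carbazole bis(oxazoline) ligand (12 mol %), Et3N (20 mol %), Mn, Me3SiCl, THF, rt; aq. citric acid; PPTS, CH2Cl2, rt
Reagents that add atoms: none
Why: Chromium-catalysed asymmetric Nozaki–Hiyama–Kishi-type 2-(alkoxycarbonyl)allylation, in which the allylchromium species from 6 adds 1,2 to the aldehyde through a closed six-membered transition state and the chiral ligand selects the aldehyde face that gives the S carbinol carbon (the vinyl bromide is inert without a nickel co-catalyst); acid then removes the Me3Si group and closes the γ-lactone.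

Step 6
Reactants: 9 (5S)-5-[1-bromo-3-{[tert-butyl(dimethyl)silyl]oxy}prop-1-en-2-yl]-3-methylideneoxolan-2-one
Product: 10 (1S,5S)-4-({[tert-butyl(dimethyl)silyl]oxy}methyl)-6-oxabicyclo[3.2.1]oct-3-en-7-one
Conditions: Bu3SnH (1.3 equiv) and AIBN (0.2 equiv) by syringe pump over 8 h, benzene (5 mM), 80 °C
Reagents that add atoms: none
Why: Bu3Sn• abstracts bromine from either geometric isomer of 9 to give a rapidly inverting σ-vinyl radical at the =CH carbon, which adds 6-endo-trig to the exocyclic CH2 of the α-methylene lactone (the β-carbon of an acrylate, the electronically preferred terminus), and the resulting tertiary radical next to the lactone carbonyl takes hydrogen from Bu3SnH. The closest known reaction type is the tin hydride vinyl radical cyclisation, in the variant where an acrylate tethered through its α-carbon closes 6-endo. One ring is closed, the cyclohexene, in 6-endo-trig mode, and together with the existing lactone it forms the bridged 6-oxabicyclo[3.2.1]octene. The one new stereocentre (the carbon α to the lactone carbonyl, later the ring carbon that carries the side chain) is controlled by the two-atom C(=O)–O bridge, which can only span the new ring cis, so hydrogen is delivered to the outer face and the configuration follows from the 5S carbinol carbon. The step needs 6-endo over 5-exo closure, secured by the fully substituted inner alkene carbon and its conjugation with the carbonyl (5-exo would give a primary radical in a strained 2-oxabicyclo[2.2.1]heptene), and cyclisation over direct reduction of the vinyl radical, secured by slow addition of the stannane at high dilution. A radical is chosen because a polar or syn-carbometalation pathway would need a bridgehead enolate or a metal on the inner face of the bicycle.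

Step 7
Reactants: 10 (1S,5S)-4-({[tert-butyl(dimethyl)silyl]oxy}methyl)-6-oxabicyclo[3.2.1]oct-3-en-7-one
Product: 11 (1S,5S)-4-({[tert-butyl(dimethyl)silyl]oxy}methyl)-6-oxabicyclo[3.2.1]oct-3-en-7-ol
Conditions: i-Bu2AlH (1.1 equiv), CH2Cl2, −78 °C; aq. potassium sodium tartrate
Reagents that add atoms: none
Why: DIBAL-H reduction of a lactone at −78 °C should stop at the aluminium hemiacetal and give the lactol on work-up; the new hemiacetal centre is of no consequence.

Step 8
Reactants: 11 (1S,5S)-4-({[tert-butyl(dimethyl)silyl]oxy}methyl)-6-oxabicyclo[3.2.1]oct-3-en-7-ol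
Product: 13 (1S,5S)-2-({[tert-butyl(dimethyl)silyl]oxy}methyl)-5-ethynylcyclohex-2-en-1-ol, via hydroxy aldehyde 12 (not isolated)
Conditions: MeC(O)C(N2)P(O)(OMe)2, K2CO3, MeOH, 0 °C to rt
Reagents that add atoms: dimethyl (1-diazo-2-oxopropyl)phosphonate, CC(=O)C(=[N+]=[N-])P(=O)(OC)OC
Why: Ohira–Bestmann (Seyferth–Gilbert) homologation of the hydroxy aldehyde in ring–chain equilibrium with the lactol should give the terminal alkyne and free the ring hydroxyl; the carbon α to the aldehyde is expected to stay cis because only the cis aldehyde can close back to the lactol.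

Step 9
Reactants: 13 (1S,5S)-2-({[tert-butyl(dimethyl)silyl]oxy}methyl)-5-ethynylcyclohex-2-en-1-ol
Product: 14 (1S,5S)-5-ethynyl-2-(hydroxymethyl)cyclohex-2-en-1-ol
Conditions: Bu4NF, THF, 0 °C
Reagents that add atoms: none
Why: Fluoride-mediated silyl ether cleavage should free the primary allylic alcohol without affecting the alkyne or the stereocentres.

Step 10
Reactants: 14 (1S,5S)-5-ethynyl-2-(hydroxymethyl)cyclohex-2-en-1-ol
Product: 15 [(4S,6S)-4-ethynyl-6-hydroxycyclohex-1-en-1-yl]methyl 2-methylpropanoate
Conditions: i-PrCOCl (1.05 equiv), 2,4,6-collidine, CH2Cl2, −78 °C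
Reagents that add atoms: 2-methylpropanoyl chloride, CC(C)C(Cl)=O
Why: Kinetically controlled O-acylation with a slight excess of acid chloride and a hindered pyridine base should esterify the primary allylic hydroxyl in preference to the secondary one.

Step 11
Reactants: 16 [(2S)-2-methyloxiran-2-yl]methanol
Product: 17 (2R)-2-methylpent-4-ene-1,2-diol
Conditions: CH2=CHMgBr (3 equiv), CuI (10 mol %), THF, −30 to 0 °C
Reagents that add atoms: vinylmagnesium bromide, C=C[Mg]Br
Why: Copper-catalysed Grignard opening of the 2,2-disubstituted epoxide by SN2 attack at its CH2 terminus should give the homoallylic tertiary alcohol with the quaternary centre untouched (the descriptor changes from S to R only through the change in priorities).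

Step 12
Reactants: 17 (2R)-2-methylpent-4-ene-1,2-diol
Product: 18 (2R)-2-hydroxy-2-methylpent-4-en-1-yl 2-methylpropanoate
Conditions: i-PrCOCl (1.05 equiv), pyridine, CH2Cl2, 0 °C
Reagents that add atoms: 2-methylpropanoyl chloride, CC(C)C(Cl)=O
Why: Acylation of a primary alcohol in the presence of a tertiary one should be fully selective.

Step 13
Reactants: 15 [(4S,6S)-4-ethynyl-6-hydroxycyclohex-1-en-1-yl]methyl 2-methylpropanoate; 18 (2R)-2-hydroxy-2-methylpent-4-en-1-yl 2-methylpropanoate
Product: 19 [(4S,6S)-6-hydroxy-4-[(4E,6R)-6-hydroxy-6-methyl-7-(2-methylpropanoyloxy)hepta-1,4-dien-2-yl]cyclohex-1-en-1-yl]methyl 2-methylpropanoate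
Conditions: [CpRu(MeCN)3]PF6 (10 mol %), 15 (1.0 equiv), 18 (1.3 equiv), acetone, rt
Reagents that add atoms: none
Why: Ruthenium-catalysed alkene–alkyne Alder-ene coupling, in which the ruthenacyclopentene from the terminal alkyne and the monosubstituted alkene undergoes β-hydride elimination and reductive elimination, should give the branched 1,4-diene with the E disubstituted alkene and leave all stereocentres untouched.

**Compound list**

1 | 2,2-dimethyl-1,3-dioxan-5-one | CC1(C)OCC(=O)CO1 | starting material
2 | 5-(bromomethylidene)-2,2-dimethyl-1,3-dioxane | CC1(C)OCC(=CBr)CO1 | intermediate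
3 | 2-(bromomethylidene)propane-1,3-diol | OCC(=CBr)CO | intermediate
4 | 3-bromo-2-({[tert-butyl(dimethyl)silyl]oxy}methyl)prop-2-en-1-ol (E/Z mixture) | OCC(=CBr)CO[Si](C)(C)C(C)(C)C | intermediate
5 | 3-bromo-2-({[tert-butyl(dimethyl)silyl]oxy}methyl)prop-2-enal (E/Z mixture) | O=CC(=CBr)CO[Si](C)(C)C(C)(C)C | intermediate
6 | ethyl 2-(bromomethyl)prop-2-enoate | C=C(CBr)C(=O)OCC | starting material
7 | ethyl (4S)-6-bromo-5-({[tert-butyl(dimethyl)silyl]oxy}methyl)-2-methylidene-4-[(trimethylsilyl)oxy]hex-5-enoate (E/Z mixture) | C=C(C[C@H](O[Si](C)(C)C)C(=CBr)CO[Si](C)(C)C(C)(C)C)C(=O)OCC | intermediate (not isolated)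
8 | ethyl (4S)-6-bromo-5-({[tert-butyl(dimethyl)silyl]oxy}methyl)-4-hydroxy-2-methylidenehex-5-enoate (E/Z mixture) | C=C(C[C@H](O)C(=CBr)CO[Si](C)(C)C(C)(C)C)C(=O)OCC | intermediate (not isolated)
9 | (5S)-5-[1-bromo-3-{[tert-butyl(dimethyl)silyl]oxy}prop-1-en-2-yl]-3-methylideneoxolan-2-one (E/Z mixture) | C=C1C[C@H](OC1=O)C(=CBr)CO[Si](C)(C)C(C)(C)C | intermediate
10 | (1S,5S)-4-({[tert-butyl(dimethyl)silyl]oxy}methyl)-6-oxabicyclo[3.2.1]oct-3-en-7-one | O=C1O[C@H]2C[C@@H]1CC=C2CO[Si](C)(C)C(C)(C)C | intermediate
11 | (1S,5S)-4-({[tert-butyl(dimethyl)silyl]oxy}methyl)-6-oxabicyclo[3.2.1]oct-3-en-7-ol (both hemiacetal epimers) | OC1O[C@H]2C[C@@H]1CC=C2CO[Si](C)(C)C(C)(C)C | intermediate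
12 | (1S,5S)-4-({[tert-butyl(dimethyl)silyl]oxy}methyl)-5-hydroxycyclohex-3-ene-1-carbaldehyde | O=C[C@H]1CC=C(CO[Si](C)(C)C(C)(C)C)[C@@H](O)C1 | intermediate (not isolated)
13 | (1S,5S)-2-({[tert-butyl(dimethyl)silyl]oxy}methyl)-5-ethynylcyclohex-2-en-1-ol | C#C[C@H]1CC=C(CO[Si](C)(C)C(C)(C)C)[C@@H](O)C1 | intermediate
14 | (1S,5S)-5-ethynyl-2-(hydroxymethyl)cyclohex-2-en-1-ol | C#C[C@H]1CC=C(CO)[C@@H](O)C1 | intermediate
15 | [(4S,6S)-4-ethynyl-6-hydroxycyclohex-1-en-1-yl]methyl 2-methylpropanoate | C#C[C@H]1CC=C(COC(=O)C(C)C)[C@@H](O)C1 | intermediate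
16 | [(2S)-2-methyloxiran-2-yl]methanol | C[C@]1(CO)CO1 | starting material
17 | (2R)-2-methylpent-4-ene-1,2-diol | C=CC[C@@](C)(O)CO | intermediate
18 | (2R)-2-hydroxy-2-methylpent-4-en-1-yl 2-methylpropanoate | C=CC[C@@](C)(O)COC(=O)C(C)C | intermediate
19 | [(4S,6S)-6-hydroxy-4-[(4E,6R)-6-hydroxy-6-methyl-7-(2-methylpropanoyloxy)hepta-1,4-dien-2-yl]cyclohex-1-en-1-yl]methyl 2-methylpropanoate | C=C(C/C=C/[C@@](C)(O)COC(=O)C(C)C)[C@H]1CC=C(COC(=O)C(C)C)[C@@H](O)C1 | target

**Step count**

Total: 13 steps. Longest linear sequence: 11 steps (steps 1 to 10, then step 13).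

**Steps most likely to fail**

Step 6 (key step). What may go wrong: the vinyl radical is reduced by the stannane, or closes 5-exo, before it reaches the exocyclic CH2 across the rigid lactone (premature hydrogen transfer or loss of regiocontrol in the ring closure). Fallback: the order of the two ring closures is inverted. It sets out from hydroxy ester 8, isolated after the citric acid work-up of step 5 by leaving out the PPTS treatment. The same Bu3SnH/AIBN conditions on this open-chain α-substituted acrylate are an unstrained 6-endo vinyl radical cyclisation and should give ethyl (5S)-4-({[tert-butyl(dimethyl)silyl]oxy}methyl)-5-hydroxycyclohex-3-ene-1-carboxylate F1 as a mixture of epimers at the ester-bearing carbon. DBU in toluene at 80 °C should then epimerise that carbon and lactonise the cis isomer, which drains the mixture into 10, where the route is rejoined.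

Step 5. What may go wrong: poor facial selectivity of the allylchromium addition to this α-branched β-bromo enal, or reductive loss of the vinyl bromide. Fallback: bond formation and stereocontrol are separated. From 5, a zinc Barbier reaction with 6 (Zn dust, aq. NH4Cl, THF) should give racemic ethyl 6-bromo-5-({[tert-butyl(dimethyl)silyl]oxy}methyl)-4-hydroxy-2-methylidenehex-5-enoate F2. Dess–Martin periodinane should oxidise it to ethyl 6-bromo-5-({[tert-butyl(dimethyl)silyl]oxy}methyl)-2-methylidene-4-oxohex-5-enoate F3. Corey–Bakshi–Shibata reduction of this alkenyl ketone (Me-CBS oxazaborolidine, catecholborane, −78 °C, catalyst enantiomer chosen for the S alcohol) should give 8, and PPTS as in step 5 closes the lactone, so the route is rejoined at 9.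

Step 13. What may go wrong: loss of regiocontrol in the ruthenacycle (linear instead of branched 1,4-diene), or catalyst inhibition by the free allylic alcohol. Fallback: the branched connection is fixed by two regiodefined partners. From 15, ruthenium-catalysed Markovnikov hydrosilylation ((EtO)3SiH, [Cp*Ru(MeCN)3]PF6, CH2Cl2) should give the geminal vinylsilane [(4S,6S)-6-hydroxy-4-[1-(triethoxysilyl)ethenyl]cyclohex-1-en-1-yl]methyl 2-methylpropanoate F4. From 18, palladium-catalysed linear allylic C–H acetoxylation (Pd(OAc)2, benzoquinone, DMSO/AcOH) should give the E allylic acetate (2R,3E)-5-(acetyloxy)-2-hydroxy-2-methylpent-3-en-1-yl 2-methylpropanoate F5. A fluoride-promoted Hiyama-type allyl–alkenyl coupling of F4 with F5 (Pd2(dba)3, Bu4NF, THF), at the unhindered allyl terminus, should then give 19 directly.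

**Further compounds**

F1 | step 6 | ethyl (5S)-4-({[tert-butyl(dimethyl)silyl]oxy}methyl)-5-hydroxycyclohex-3-ene-1-carboxylate (epimers at C1) | CCOC(=O)C1CC=C(CO[Si](C)(C)C(C)(C)C)[C@@H](O)C1
F2 | step 5 | ethyl 6-bromo-5-({[tert-butyl(dimethyl)silyl]oxy}methyl)-4-hydroxy-2-methylidenehex-5-enoate (racemic, E/Z mixture) | C=C(CC(O)C(=CBr)CO[Si](C)(C)C(C)(C)C)C(=O)OCC
F3 | step 5 | ethyl 6-bromo-5-({[tert-butyl(dimethyl)silyl]oxy}methyl)-2-methylidene-4-oxohex-5-enoate (E/Z mixture) | C=C(CC(=O)C(=CBr)CO[Si](C)(C)C(C)(C)C)C(=O)OCC
F4 | step 13 | [(4S,6S)-6-hydroxy-4-[1-(triethoxysilyl)ethenyl]cyclohex-1-en-1-yl]methyl 2-methylpropanoate | C=C([Si](OCC)(OCC)OCC)[C@H]1CC=C(COC(=O)C(C)C)[C@@H](O)C1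
F5 | step 13 | (2R,3E)-5-(acetyloxy)-2-hydroxy-2-methylpent-3-en-1-yl 2-methylpropanoate | CC(=O)OC/C=C/[C@@](C)(O)COC(=O)C(C)C
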